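At early times the starting material and the other conformer, charged in equal amounts, begin to trade places while their exits are already open, and the questions below concern what survives that start.

    other conformer → isomer of the product (k1 = 0.52 /s)
    target → over-reaction product (k2 = 2.9 × 10⁻⁴ /s)
    other conformer ⇌ third conformer (K3 = 1.1, k3 = 0.23 /s)
    starting material → target (k4 = 0.30 /s)
    starting material ⇌ other conformer, settled at all times (K5 = 2.6)
    2 other conformer → homo dimer (k6 = 1900 /M/s)
    third conformer → third product (k7 = 8.1 /s)

all flasks: other conformer 1.00 equiv; time 4.0 s

| run | starting material |
|---|---|
| spring | 1.0 mM |
| noon | 2.0 mM |
| autumn | 4.0 mM |
| dusk | 8.0 mM |
| dawn | 15 mM |

* share of target in all that became target or isomer of the product or third product for spring, noon, autumn, dusk, dawn, in this order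
* how that number moves from the first to the last of them (falls all the way / falls, then rises / rises all the way / rises, then falls / hardly changes)

- percentages count the starting material that a species holds: one homo dimer counts as two
- two of one species on the left: rate k times its square, two consumed each time
- the share counts what is present at the end, not what went on to other products
- "hardly changes" means that all values lie within two and a half points (for a concentration: within two and a half percent of the largest)
- run time (spring): 4.0 s

What does the flask look like after its first instants? The fast balance holds [other conformer] at 2.6 times [starting material], so I follow one pool with one concentration, as one follows a single tank feeding several drains.

And the drains? Target leaves at 0.30 /s per unit of [starting material], and the isomer of the product leaves at 1.35 /s on the same footing, since its step draws on [other conformer].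

But the third conformer can go back, so what does that exit count for? It returns at 0.209 /s and goes forward to third product at 8.1 /s, much faster, so 97.5 % of what enters passes through, which makes that exit worth 0.583 /s per unit of [starting material].

What do you carry away from that? The exit share of target, which is the target exit divided by the sum of the exits, each written per unit of [starting material]. I reckon it as 13.4 %, and it contains no concentration; this is the Curtin–Hammett case, in which a fast balance and the exit constants give the product ratio.

Surely the homo dimer, which goes with the square of [other conformer], moves that number? That is the weak spot, so I look for the crossing. The dimer outruns the exits above [other conformer] of 0.226 mM, and the spring flask starts, after the balance, at 1.44 mM, higher than that. So the dimer shrinks what reaches the exits, but each exit still runs at a constant times [starting material], with third product following through the third conformer, and the amounts, being those rates summed over time, keep their ratio.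

And the loss of target? Its half-life in spring is 40 min, longer than the run of 4.0 s, so I drop it and commit to a flat row at 13.4 %.

The forecast gives 13.4 %, 13.4 %, 13.4 %, 13.4 % and 13.4 %, and calls the shape "hardly changes", on the ground that “The second-order dimerisation only shrinks the total yield at higher loading”.

The simulation gives 13.4 %, 13.4 %, 13.4 %, 13.4 % and 13.4 %, and the shape is "hardly changes".

The exit share of 13.4 % holds from spring to dawn because the balance between starting material and other conformer makes the exits draw on one pool. With that balance taken away, the share goes from 13.4 % to 66.9 % in the spring flask and from 13.4 % to 92.6 % in the dawn flask. In the dawn flask at 4.00 s, homo dimer holds 95.2 % of the charge and the exit products together hold 4.68 %, of which the exit share gives target 0.627 %.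

The rate constants are made up; the run is a simulation.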